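## Structural features

The target is a spiro[chromane-2,2'-norbornane]. A dihydropyran ring (O1, C2, C3, C4, C4a, C8a) is fused to a fully substituted benzene ring and joined through the spiro carbon C2 to a 3',3'-dimethylbicyclo[2.2.1]heptane. Chroman atoms are unprimed and norbornane atoms primed throughout.

The benzene ring is a 2,4-diformylphloroglucinol monoether: OH at C5 and C7, CHO at C6 and C8, O1 on C8a, and the isobutyl-bearing C4 on C4a.

There are four stereocentres. The bridgeheads are C1' (R) and C4' (S). The spiro carbon C2 (R) sits directly between C1' and the quaternary C3', with O1 endo and C3 exo on the norbornane. C4 (S) is separated from C2 by the C3 methylene.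

The fragile groups are the tertiary, neopentyl-type alkyl aryl ether C2–O1 (acid would give a 2-norbornyl cation and Wagner–Meerwein shifts), the two aryl aldehydes, and the free phloroglucinol once unveiled.

The real difficulty is to make the O1 bond at the most hindered carbon with defined configuration, to relate C4 to the norbornane across C3, and to bring in two formyl groups without Lewis acids.

The key step exploits the fact that the C6 and C8 formyl groups are ortho/para to C8a, C5 and C7. With fluorine at these three positions the ring is an SNAr acceptor, so O1–C8a can be closed from a pre-formed C2 alkoxide, and the same activation later turns C5–F and C7–F into the phenols.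

## Logic of the disconnections

**17 to 16.** No skeletal bond is cut; the O–H groups at C5 and C7 become O–CH2CH2SiMe3. The last operation should touch neither the formyl groups nor the C2–O1 ether, and fluoride-induced fragmentation does this without acid, hydrogen or Lewis acid. The free diformylphloroglucinol therefore appears only at the end. The demand is that both ethers of 16 fragment near room temperature.

**16 to 15.** The C5–O and C7–O bonds are cut back to C–F. Both carbons are SNAr-active (C7 between two formyl groups; C5 ortho to the C6 and para to the C8 formyl group). The gain is that no oxygen substituent has to survive the organometallic steps. The demand is two intermolecular substitutions by a primary alkoxide, one at the crowded C5, without exchange at C8a.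

**15 to 14.** The O1–C8a bond is cut and the pyran ring opens. C8a is ortho to one formyl group and para to the other, and the C2–O bond stays intact, so C2 keeps its configuration and never becomes a cation. In 14 both C2 and C4 are already set. The demand is that the tertiary alkoxide attacks an ortho fluoride faster than anything attacks the para fluoride or the formyl groups.

**14 to 12.** The two aryl–CHO bonds are cut. The ring C–H bonds between two fluorines are the most acidic sites, so lithiation installs both formyl groups without electrophilic substitution. The gain is an aryl group that is inert up to this point. The demand is a second metalation while the first formyl group is masked in the flask, and no base contact of 14 before step 8.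

**12 to 11.** The C3–H and C4–H bonds are removed to give the C3=C4 alkene. C4 is 1,3 to the tertiary OH, which can steer a cationic iridium catalyst. The stereocentre is thus reduced to an alkene geometry. The demand is the E isomer (isobutyl cis to C2) and delivery of hydrogen through the O-bound catalyst.

**11 to 9 and 10.** The C4–CH2(isobutyl) bond is cut. An sp2–sp3 cross-coupling retains the alkene geometry, and the isobutyl group comes from a commercial zinc reagent. The demand is iodine on C4, cis to C2.

**9 to 7.** C4–I and C3–H are removed to give the C3≡C4 alkyne. The propargylic oxygen directs a trans hydroalumination that fixes both regiochemistry and geometry. The demand is hydride to C3 and aluminium to C4.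

**7 to 5 and 6.** The C4–aryl bond is cut (alkyne–aryl coupling). The aryl group enters as a cheap bromide and no separate aryl acetylene has to be made. The demand is tolerance of the free tertiary OH.

**5 to 3 and 4.** The C2–C3 bond is cut. Carbonyl addition is the only event that creates C2, and exo attack puts O endo. The gain is a ketone with only the two bridgehead stereocentres. The demand is exo selectivity on a hindered but non-enolisable ketone.

**3 to 1.** The C2=O bond is traced to the exocyclic C=CH2. The terpene supplies C1', C4' and the gem-dimethyl C3' in one purchase. The demand is cleavage without skeletal rearrangement and a starting material of high enantiomeric purity.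

## Other disconnections considered

**Alternative 1:** The cut is C2–C3' together with the C3–CH2 bond of a cyclobutane, so the norbornane is closed on a chromone instead of being bought. Irradiation of chromone A1 would give an enone–alkene [2+2] cycloaddition: first C2–C3' through a five-membered ring, then C3–CH2, to give photoadduct A2. The C3–CH2 bond, alpha to the C4 ketone, would then be cut reductively to reveal the second methyl group.

- In its favour: two C–C bonds, two quaternary centres (C2, C3') and the bicycle form in one step. The cis tether forces an exo-fused cyclobutane, so O1 ends endo by geometry. On the C2 configuration this is at least the equal of the chosen exo addition, arguably more rigid.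
- Against it: A1 needs an enantiopure cis-1,3-disubstituted cyclopentane, whereas 1 supplies both bridgeheads. The reductive scission must break C3–CH2 and not C2–C3; both are alpha to the ketone, and C2–C3 cleavage would give an oxygen-stabilised tertiary radical. C4 still carries a carbonyl, so the isobutyl group must be added and the oxygen removed with stereocontrol.
- Comparison: the endgame needs cleavage of two methyl ethers and two electrophilic formylations on the finished tertiary ether, which the chosen plan avoids. The mechanism is an excited-state diradical path against a polar addition–elimination. The step count would be clearly higher.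

**Alternative 2:** The cut is C2–C1'. A metal hydride catalyst such as Fe(acac)3 with PhSiH3 would transfer a hydrogen atom to C3 of the enol ether in 4H-chromene A3. The tertiary, oxygen-stabilised C2 radical would add to one olefinic carbon of the cyclopentene and close the bicycle to give A4.

- In its favour: neutral, mild conditions selective for the electron-rich enol ether. C4 and the isobutyl group are in place before the norbornane exists, so no late hydrogenation is needed; on this point it is better than the chosen plan. It also avoids ozone and stoichiometric aluminium, zinc and lithium reagents.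
- Against it: the radical face and the choice between the two olefinic carbons give four stereochemical outcomes. C2, C1' and C4' would all be set in this step, with only the remote C4 as controller. In the chosen plan the bridgeheads are bought and C2 comes from a well-precedented exo addition.
- Comparison: closure to the strained bicycle must outrun simple reduction of the C2 radical. A4 still needs demethylation and double formylation on the acid-sensitive ether. Step economy would be roughly equal.

**Alternative 3:** The cuts are O1–C8a and C4–C4a. The alkoxide of β-hydroxy ester A5 would add to the aryne released from silyl triflate A6 by fluoride, and the aryl anion would acylate on the ester to give chromanone A7.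

- In its favour: two bonds and the pyranone ring form in one step. A5 is one exo enolate addition away from 3, so the logic for C2 (bond to oxygen made at the ketone, never broken) is the same as in the chosen plan, an equal point. The core is reached in fewer steps, a better point. The methoxy group next to the aryne bond directs the regiochemistry correctly.
- Against it: the alkoxide of a tertiary β-hydroxy ester can revert by retro-aldol cleavage to 3. A hindered alkoxide is a slow aryne trap, and the aryl anion may be protonated before it acylates.
- Comparison: A7 then needs isobutyl addition next to the peri methoxy group, stereocontrolled removal of the C4 oxygen, demethylation and double formylation. The steps saved early would be spent late under conditions that threaten C2–O1.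

Key step: step 8

**Remarks on the chemistry**

- Correction to the endgame pattern: in 15 only C7–F lies between two formyl groups; C5–F lies between the C6 formyl group and C4a and is activated ortho by the C6 and para by the C8 formyl group, which should still suffice.
- Assumption: (−)-camphene of high enantiomeric purity is used, or the purity is raised by crystallisation of an early solid intermediate; every later stereocentre is relayed from it.
- Design changes: the alkyne is built by ethynylation of the ketone and aryl coupling, which removes one step and the separate aryl acetylene. The masked phenols are unveiled from 2-(trimethylsilyl)ethyl ethers with fluoride instead of from benzyl ethers.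
- The E geometry of 11 is a requirement of step 6: by the rotamer analysis, O-directed delivery should give 4S from the E isomer and undirected delivery should give 4S from the Z isomer.

## Route

Step 1
Reactants: 1 (1S,4R)-(−)-camphene
Product: 3 (1R,4S)-3,3-dimethylbicyclo[2.2.1]heptan-2-one (camphenilone), via primary ozonide 2 (not isolated)
Conditions: O3, CH2Cl2/MeOH (4:1), −78 °C; then Me2S, −78 °C → rt
Reagents that add atoms: ozone, [O-][O+]=O
Why: Ozonolysis of the exocyclic 1,1-disubstituted alkene with reductive work-up; 2 fragments to the ketone and a methanol-trapped carbonyl oxide, and Me2S reduces all peroxidic material to 3 and formaldehyde. The bridgeheads are untouched and 3 cannot enolise.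

Step 2
Reactants: 3 camphenilone; 4 lithium acetylide ethylenediamine complex
Product: 5 (1R,2S,4S)-2-ethynyl-3,3-dimethylbicyclo[2.2.1]heptan-2-ol (2-exo-ethynyl, 2-endo-hydroxy)
Conditions: 4 (1.5 equiv), THF, 0 °C → rt; aq. NH4Cl
Reagents that add atoms: none
Why: 1,2-Addition of an acetylide to a non-enolisable ketone. The slim nucleophile should enter from the exo face, as in additions to fenchone and norbornan-2-ones, because the endo face is blocked by the endo hydrogens at C5 and C6 as well as the endo methyl group; this sets C2 with O endo and carbon exo.

Step 3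
Reactants: 5 ethynyl carbinol; 6 2-bromo-1,3,5-trifluorobenzene
Product: 7 (1R,2R,4S)-3,3-dimethyl-2-[(2,4,6-trifluorophenyl)ethynyl]bicyclo[2.2.1]heptan-2-ol
Conditions: Pd(PPh3)2Cl2 (3 mol%), CuI (5 mol%), iPr2NH, THF, 60 °C, degassed
Reagents that add atoms: none
Why: Sonogashira coupling. The electron-poor aryl bromide adds readily to zerovalent palladium, and tertiary propargylic alcohols are standard alkyne partners; no stereocentre is involved.

Step 4
Reactants: 7 aryl alkynyl carbinol
Product: 9 (1R,2S,4S)-2-[(Z)-2-iodo-2-(2,4,6-trifluorophenyl)ethenyl]-3,3-dimethylbicyclo[2.2.1]heptan-2-ol, via sodium alkenylaluminate 8 (not isolated)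
Conditions: NaAlH2(OCH2CH2OCH3)2 (2.2 equiv), THF, 0 °C → rt; EtOAc, 0 °C; then I2, THF, −78 °C → 0 °C; aq. potassium sodium tartrate, Na2S2O3
Reagents that add atoms: iodine, [I][I]
Why: Alkoxide-directed trans-hydroalumination of a propargylic alcohol, then iodinolysis of the C–Al bond with retention. Hydride goes to C3 and aluminium to the aryl-bearing C4 inside a five-membered O–Al–C ring, so iodine ends on C4 cis to C2 (Z) and the aryl group trans.

Step 5
Reactants: 9 (Z)-alkenyl iodide; 10 isobutylzinc bromide
Product: 11 (1R,2S,4S)-3,3-dimethyl-2-[(E)-4-methyl-2-(2,4,6-trifluorophenyl)pent-1-en-1-yl]bicyclo[2.2.1]heptan-2-ol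
Conditions: 10 (3 equiv), Pd(dppf)Cl2 (5 mol%), THF, rt → 50 °C
Reagents that add atoms: none
Why: Negishi coupling of an alkenyl iodide with a primary alkylzinc reagent, with retention of geometry. The wide-bite-angle diphosphine favours reductive elimination over β-hydride elimination; the first equivalent of 10 is consumed by the OH group.

Step 6
Reactants: 11 (E)-alkene
Product: 12 (1R,2R,4S)-3,3-dimethyl-2-[(2S)-4-methyl-2-(2,4,6-trifluorophenyl)pentyl]bicyclo[2.2.1]heptan-2-ol
Conditions: [Ir(cod)(PCy3)(py)]PF6 (5 mol%), H2 (1–4 bar), CH2Cl2, 0 °C → rt
Reagents that add atoms: none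
Why: Hydroxyl-directed homogeneous hydrogenation. With O bound to iridium, the rotamer that places the C2–C1' bond in the alkene plane next to the cis isobutyl CH2 has the least 1,3-allylic strain (CMe2 turned away), so both hydrogens should arrive on the face where O sits, which for the E alkene is 4S. A tertiary allylic alcohol cannot isomerise to a ketone.

Step 7
Reactants: 12 saturated tertiary alcohol
Product: 14 2,4,6-trifluoro-5-{(2S)-1-[(1R,2R,4S)-2-hydroxy-3,3-dimethylbicyclo[2.2.1]heptan-2-yl]-4-methylpentan-2-yl}benzene-1,3-dicarbaldehyde, via dilithium hemiaminolate 13 (not isolated)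
Conditions: LiN(iPr)2 (2.2 equiv), THF, −78 °C; DMF (1.05 equiv), −78 °C; LiN(iPr)2 (1.5 equiv), −78 °C; DMF (3 equiv), −78 → −50 °C; inverse quench into cold 1 M HCl
Reagents that add atoms: N,N-dimethylformamide, CN(C)C=O
Why: Directed ortho-metalation and formylation. Each ring C–H lies between two fluorines and is removed at −78 °C; the first formyl group stays masked as the lithium hemiaminolate in 13 while the second site is metalated. The acidic inverse quench protonates the liberated dimethylamine before it can displace a fluoride.

Step 8
Reactants: 14 trifluoro dialdehyde tertiary alcohol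
Product: 15 (2R,4S,1'R,4'S)-5,7-difluoro-4-isobutyl-3',3'-dimethylspiro[chromane-2,2'-bicyclo[2.2.1]heptane]-6,8-dicarbaldehyde
Conditions: NaH (1.3 equiv), 15-crown-5 (0.1 equiv), THF (0.02 M), 0 °C → rt
Reagents that add atoms: none
Why: NaH converts the tertiary alcohol into its sodium alkoxide, which adds to an ortho C–F carbon (the future C8a) to give a Meisenheimer anion delocalised into the ortho (future C8) and para (future C6) formyl groups; loss of fluoride restores the arene and is irreversible. The closest known reaction type is the base-mediated intramolecular SNAr O-arylation of alcohols, tertiary ones included, by ortho-fluoro aryl aldehydes and ketones to give chromans. The pyran ring closes in a 6-exo-trig mode, the alkoxide reaching the sp2 carbon from above the ring plane through the C2–C3–C4 tether. No stereocentre is created: the C2–O bond dates from step 2 and is not broken, so O stays endo and no C2 cation can form, and C4–H is not acidified because both formyl groups are meta to the ring carbon that carries C4. The step needs ortho over para substitution and intramolecular over intermolecular attack: the para fluoride, though the most activated, is out of reach of the three-atom tether, and the two ortho fluorides interchange by rotation about the C4–aryl bond, so either gives 15. A hydride base that brings no competing nucleophile, and dilution, secure the rest; alkoxide and silylamide bases are avoided because they would attack the para fluoride or the formyl groups.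

Step 9
Reactants: 15 difluoro dialdehyde spiro chroman
Product: 16 (2R,4S,1'R,4'S)-4-isobutyl-3',3'-dimethyl-5,7-bis[2-(trimethylsilyl)ethoxy]spiro[chromane-2,2'-bicyclo[2.2.1]heptane]-6,8-dicarbaldehyde
Conditions: Me3SiCH2CH2OH (2.6 equiv), NaH (2.5 equiv), THF, 0 °C; then 15, 0 °C → rt (40 °C if C5 lags)
Reagents that add atoms: 2-(trimethylsilyl)ethanol, C[Si](C)(C)CCO
Why: Two intermolecular SNAr substitutions by a primary alkoxide. C7–F lies between both formyl groups and C5–F is ortho to the C6 and para to the C8 formyl group. The tertiary alkoxide at C8a is a far poorer leaving group than fluoride, and hemiacetal formation at the formyl groups is reversible.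

Step 10
Reactants: 16 bis(silylethyl) ether
Product: 17 (2R,4S,1'R,4'S)-5,7-dihydroxy-4-isobutyl-3',3'-dimethylspiro[chromane-2,2'-bicyclo[2.2.1]heptane]-6,8-dicarbaldehyde (CNP0150011.1)
Conditions: Bu4NF (3 equiv), THF, 0 °C → rt; aq. NH4Cl
Reagents that add atoms: none
Why: Fluoride-induced β-elimination of aryl 2-(trimethylsilyl)ethyl ethers: fluoride attacks silicon, ethene is lost, and the phenoxide is stabilised by the ortho formyl groups. No acid, hydrogen or Lewis acid meets the formyl groups or the C2–O1 ether.

## Compound list

1 | (1S,4R)-(−)-camphene (2,2-dimethyl-3-methylenebicyclo[2.2.1]heptane) | C=C2[C@@H]1CC[C@@H](C1)C2(C)C | starting material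
2 | primary ozonide of 1 (spiro 1,2,3-trioxolane on the former alkene carbons, formed in the flask) | C1OOOC12[C@@H]3CC[C@@H](C3)C2(C)C | intermediate
3 | (1R,4S)-3,3-dimethylbicyclo[2.2.1]heptan-2-one (camphenilone) | O=C2[C@@H]1CC[C@@H](C1)C2(C)C | intermediate
4 | lithium acetylide ethylenediamine complex | [Li+].[C-]#C.NCCN | starting material
5 | (1R,2S,4S)-2-ethynyl-3,3-dimethylbicyclo[2.2.1]heptan-2-ol (exo-ethynyl, endo-OH) | C#C[C@@]2(O)[C@@H]1CC[C@@H](C1)C2(C)C | intermediate
6 | 2-bromo-1,3,5-trifluorobenzene | Fc1cc(F)c(Br)c(F)c1 | starting material
7 | (1R,2R,4S)-3,3-dimethyl-2-[(2,4,6-trifluorophenyl)ethynyl]bicyclo[2.2.1]heptan-2-ol | Fc1cc(F)cc(F)c1C#C[C@@]2(O)[C@@H]1CC[C@@H](C1)C2(C)C | intermediate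
8 | sodium alkenylaluminate of 7 (five-membered O–Al–C4=C3–C2 ring, two 2-methoxyethoxy groups on aluminium, formed in the flask) | [Na+].COCCO[Al-]1(OCCOC)O[C@]2(C=C1c1c(F)cc(F)cc1F)[C@@H]1CC[C@@H](C1)C2(C)C | intermediate
9 | (1R,2S,4S)-2-[(Z)-2-iodo-2-(2,4,6-trifluorophenyl)ethenyl]-3,3-dimethylbicyclo[2.2.1]heptan-2-ol | Fc1cc(F)cc(F)c1/C(I)=C/[C@@]2(O)[C@@H]1CC[C@@H](C1)C2(C)C | intermediate
10 | isobutylzinc bromide | CC(C)C[Zn]Br | starting material
11 | (1R,2S,4S)-3,3-dimethyl-2-[(E)-4-methyl-2-(2,4,6-trifluorophenyl)pent-1-en-1-yl]bicyclo[2.2.1]heptan-2-ol (isobutyl cis to C2) | CC(C)C/C(=C\[C@@]2(O)[C@@H]1CC[C@@H](C1)C2(C)C)c1c(F)cc(F)cc1F | intermediate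
12 | (1R,2R,4S)-3,3-dimethyl-2-[(2S)-4-methyl-2-(2,4,6-trifluorophenyl)pentyl]bicyclo[2.2.1]heptan-2-ol | CC(C)C[C@H](c1c(F)cc(F)cc1F)C[C@@]2(O)[C@@H]1CC[C@@H](C1)C2(C)C | intermediate
13 | dilithium salt of the mono-formylation adduct of 12 (C2 alkoxide plus aryl CH(O−)NMe2 between two fluorines, formed in the flask) | CC(C)C[C@H](c1c(F)cc(F)c(C([O-])N(C)C)c1F)C[C@@]2([O-])[C@@H]1CC[C@@H](C1)C2(C)C.[Li+].[Li+] | intermediate
14 | 2,4,6-trifluoro-5-{(2S)-1-[(1R,2R,4S)-2-hydroxy-3,3-dimethylbicyclo[2.2.1]heptan-2-yl]-4-methylpentan-2-yl}benzene-1,3-dicarbaldehyde | CC(C)C[C@H](c1c(F)c(C=O)c(F)c(C=O)c1F)C[C@@]2(O)[C@@H]1CC[C@@H](C1)C2(C)C | intermediate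
15 | (2R,4S,1'R,4'S)-5,7-difluoro-4-isobutyl-3',3'-dimethylspiro[chromane-2,2'-bicyclo[2.2.1]heptane]-6,8-dicarbaldehyde | CC(C)C[C@H]1C[C@@]2(Oc3c(C=O)c(F)c(C=O)c(F)c31)[C@@H]1CC[C@@H](C1)C2(C)C | intermediate
16 | (2R,4S,1'R,4'S)-4-isobutyl-3',3'-dimethyl-5,7-bis[2-(trimethylsilyl)ethoxy]spiro[chromane-2,2'-bicyclo[2.2.1]heptane]-6,8-dicarbaldehyde | CC(C)C[C@H]1C[C@@]2(Oc3c(C=O)c(OCC[Si](C)(C)C)c(C=O)c(OCC[Si](C)(C)C)c31)[C@@H]1CC[C@@H](C1)C2(C)C | intermediate
17 | (2R,4S,1'R,4'S)-5,7-dihydroxy-4-isobutyl-3',3'-dimethylspiro[chromane-2,2'-bicyclo[2.2.1]heptane]-6,8-dicarbaldehyde | CC(C)C[C@H]1C[C@@]2(Oc3c(C=O)c(O)c(C=O)c(O)c31)[C@@H]1CC[C@@H](C1)C2(C)C | target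

## Step count and least certain steps

Total: 10 steps. Longest linear sequence: 10 steps from 1; the partners 4, 6 and 10 are purchased.

**Step 8 (key step).** The most likely failure is slow closure at the congested C2 alkoxide, which would let attack of one molecule's alkoxide on the para fluoride of another, or base chemistry at the formyl groups, take over.

Fallback: setting out from 12, the pyran would be closed before the ring is activated. The potassium alkoxide of 12 (KH, 18-crown-6, THF, 60 °C) would displace an ortho fluoride that is activated only by the two meta fluorines. This is the known unactivated intramolecular SNAr etherification and would give (2R,4S,1'R,4'S)-5,7-difluoro-4-isobutyl-3',3'-dimethylspiro[chromane-2,2'-bicyclo[2.2.1]heptane] F1. F1 would then be formylated twice by the protocol of step 7. The first lithiation is at C6–H between the two fluorines, passing through the lithium C6 hemiaminolate F2 in the flask; the second is at C8–H between fluorine and O1. The sequence comes back to the route at 15, and lithiation keeps Lewis acids away from the finished ether.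

**Step 6.** Poor facial selectivity would arise if hydrogen were delivered without prior O–Ir binding, through the rotamer with OH in the alkene plane and from the C1' side; this would give the C4 epimer. Ionisation of the tertiary allylic alcohol by acidic iridium hydride species, or alkene migration, is a second concern.

Fallback: setting out from 3, the other alkene geometry would be made and reduced under steric control.
- 4-Methylpent-1-yne and n-BuLi would give lithium 4-methylpent-1-ynide F3, which would add exo to 3 to give (1R,2R,4S)-3,3-dimethyl-2-(4-methylpent-1-yn-1-yl)bicyclo[2.2.1]heptan-2-ol F4.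
- Trans-hydroalumination through the sodium alkenylaluminate F5 and iodinolysis would give (1R,2S,4S)-2-[(Z)-2-iodo-4-methylpent-1-en-1-yl]-3,3-dimethylbicyclo[2.2.1]heptan-2-ol F6.
- Negishi coupling with (2,4,6-trifluorophenyl)zinc chloride F7 (from 1,3,5-trifluorobenzene, n-BuLi, then ZnCl2; Pd(P(t-Bu)3)2 as catalyst) would give (1R,2S,4S)-3,3-dimethyl-2-[(Z)-4-methyl-2-(2,4,6-trifluorophenyl)pent-1-en-1-yl]bicyclo[2.2.1]heptan-2-ol F8, with the aryl group cis to C2.
- Heterogeneous hydrogenation (Pt/C, H2, EtOAc) should approach from the C1' side, away from the exo methyl of C3'. For this geometry that is again 4S, and the route is rejoined at 12.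

**Step 7.** The second metalation may be incomplete once the dilithio species aggregates. The ortho-fluoro aryllithium may lose LiF to an aryne on warming. Liberated dimethylamine may displace an activated fluoride during the quench. Premature ring closure would only anticipate step 8.

Fallback: setting out from 12, the two formyl groups would be installed in separate operations.
- One lithiation and DMF quench would give 2,4,6-trifluoro-3-{(2S)-1-[(1R,2R,4S)-2-hydroxy-3,3-dimethylbicyclo[2.2.1]heptan-2-yl]-4-methylpentan-2-yl}benzaldehyde F9, which would be isolated.
- F9 would be treated with lithium N,N,N'-trimethylethylenediamide F10 (2 equiv) to give the chelated dilithium α-amino alkoxide F11 in the flask.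
- F11 would be metalated with n-BuLi at −78 °C and quenched with DMF and cold acid, coming back at 14.

**Step 9.** Substitution may stall after the first fluoride because the ring becomes more electron-rich and C5 is crowded. Hydride transfer from the alkoxide to a formyl group is a second risk.

Fallback: setting out from 15, the smallest alkoxide would be used and the unmasking changed to a nucleophilic dealkylation. NaOMe in MeOH/THF would give (2R,4S,1'R,4'S)-4-isobutyl-5,7-dimethoxy-3',3'-dimethylspiro[chromane-2,2'-bicyclo[2.2.1]heptane]-6,8-dicarbaldehyde F12. Heating F12 with LiCl in DMF would cleave both methyl ethers by SN2 attack at methyl; each departing phenoxide is ortho or para to formyl groups, and the tertiary ether cannot react this way. The route is rejoined at 17.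

## Further compounds

F1 | step 8 | (2R,4S,1'R,4'S)-5,7-difluoro-4-isobutyl-3',3'-dimethylspiro[chromane-2,2'-bicyclo[2.2.1]heptane] | CC(C)C[C@H]1C[C@@]2(Oc3cc(F)cc(F)c31)[C@@H]1CC[C@@H](C1)C2(C)C
F2 | step 8 | lithium C6 hemiaminolate of F1 (C6–CH(O−)NMe2, formed in the flask) | CC(C)C[C@H]1C[C@@]2(Oc3cc(F)c(C([O-])N(C)C)c(F)c31)[C@@H]1CC[C@@H](C1)C2(C)C.[Li+]
F3 | step 6 | lithium 4-methylpent-1-ynide | [Li+].[C-]#CCC(C)C
F4 | step 6 | (1R,2R,4S)-3,3-dimethyl-2-(4-methylpent-1-yn-1-yl)bicyclo[2.2.1]heptan-2-ol | CC(C)CC#C[C@@]2(O)[C@@H]1CC[C@@H](C1)C2(C)C
F5 | step 6 | sodium alkenylaluminate of F4 (five-membered O–Al–C=C–C ring, formed in the flask) | [Na+].COCCO[Al-]1(OCCOC)O[C@]2(C=C1CC(C)C)[C@@H]1CC[C@@H](C1)C2(C)C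
F6 | step 6 | (1R,2S,4S)-2-[(Z)-2-iodo-4-methylpent-1-en-1-yl]-3,3-dimethylbicyclo[2.2.1]heptan-2-ol | CC(C)C/C(I)=C/[C@@]2(O)[C@@H]1CC[C@@H](C1)C2(C)C
F7 | step 6 | (2,4,6-trifluorophenyl)zinc chloride | Fc1cc(F)c([Zn]Cl)c(F)c1
F8 | step 6 | (1R,2S,4S)-3,3-dimethyl-2-[(Z)-4-methyl-2-(2,4,6-trifluorophenyl)pent-1-en-1-yl]bicyclo[2.2.1]heptan-2-ol | CC(C)C/C(=C/[C@@]2(O)[C@@H]1CC[C@@H](C1)C2(C)C)c1c(F)cc(F)cc1F
F9 | step 7 | 2,4,6-trifluoro-3-{(2S)-1-[(1R,2R,4S)-2-hydroxy-3,3-dimethylbicyclo[2.2.1]heptan-2-yl]-4-methylpentan-2-yl}benzaldehyde | CC(C)C[C@H](c1c(F)cc(F)c(C=O)c1F)C[C@@]2(O)[C@@H]1CC[C@@H](C1)C2(C)C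
F10 | step 7 | lithium N,N,N'-trimethylethylenediamide | [Li+].C[N-]CCN(C)C
F11 | step 7 | dilithium α-amino alkoxide of F9 (C2 alkoxide plus aryl CH(O−)N(Me)CH2CH2NMe2, formed in the flask) | CC(C)C[C@H](c1c(F)cc(F)c(C([O-])N(C)CCN(C)C)c1F)C[C@@]2([O-])[C@@H]1CC[C@@H](C1)C2(C)C.[Li+].[Li+]
F12 | step 9 | (2R,4S,1'R,4'S)-4-isobutyl-5,7-dimethoxy-3',3'-dimethylspiro[chromane-2,2'-bicyclo[2.2.1]heptane]-6,8-dicarbaldehyde | CC(C)C[C@H]1C[C@@]2(Oc3c(C=O)c(OC)c(C=O)c(OC)c31)[C@@H]1CC[C@@H](C1)C2(C)C
A1 | alternative 1 | 5,7-dimethoxy-2-[(1R,3S)-3-(prop-1-en-2-yl)cyclopentyl]-4H-chromen-4-one (cis) | C=C(C)[C@H]1CC[C@H](C1)C2=CC(=O)c3c(OC)cc(OC)cc3O2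
A2 | alternative 1 | cyclobutane photoadduct: 5,7-dimethoxychroman-4-one with C2–C3' and C3–CH2 bonds, cyclobutane exo-fused on the norbornane, O1 endo | COc1cc(OC)c2C(=O)[C@H]3C[C@]4(C)[C@H]5CC[C@H](C5)[C@]34Oc2c1
A3 | alternative 2 | (4S)-2-[2-(cyclopent-3-en-1-yl)propan-2-yl]-4-isobutyl-5,7-dimethoxy-4H-chromene | CC(C)C[C@H]1C=C(Oc2cc(OC)cc(OC)c21)C(C)(C)C1CC=CC1
A4 | alternative 2 | (2R,4S,1'R,4'S)-4-isobutyl-5,7-dimethoxy-3',3'-dimethylspiro[chromane-2,2'-bicyclo[2.2.1]heptane] | CC(C)C[C@H]1C[C@@]2(Oc3cc(OC)cc(OC)c31)[C@@H]1CC[C@@H](C1)C2(C)C
A5 | alternative 3 | methyl 2-[(1R,2R,4S)-2-hydroxy-3,3-dimethylbicyclo[2.2.1]heptan-2-yl]acetate (endo-OH) | COC(=O)C[C@@]2(O)[C@@H]1CC[C@@H](C1)C2(C)C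
A6 | alternative 3 | 3,5-dimethoxy-2-(trimethylsilyl)phenyl trifluoromethanesulfonate | COc1cc(OC)c([Si](C)(C)C)c(OS(=O)(=O)C(F)(F)F)c1
A7 | alternative 3 | (2R,1'R,4'S)-5,7-dimethoxy-3',3'-dimethylspiro[chromane-2,2'-bicyclo[2.2.1]heptan]-4-one | O=C1C[C@@]2(Oc3cc(OC)cc(OC)c31)[C@@H]1CC[C@@H](C1)C2(C)C
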